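**Retrosynthetic overview**

1. Both angelates come from acylation with one preformed angelic 2,4,6-trichlorobenzoic mixed anhydride. The side-chain oxirane (C10–C11) comes from a 1,3-syn bromo diol, itself from 1,3-syn reduction of a β-hydroxy α′-bromo ketone, so C10 follows C8.
2. The C8–C9 bond comes from aldol union of a 2-substituted acrolein (C8 aldehyde) with 3-bromo-3-methylbutan-2-one.
3. Key step: the C8–O bond is made by the SeO2 ene reaction / [2,3]-sigmatropic rearrangement on the isopropenyl group.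
4. The ring functions come from (R)-carvone: Luche reduction, hydroxyl-directed epoxidation and re-oxidation give the cis-epoxy ketone; enolate hydroxylation at C3 (anti to C4) and angeloylation follow.
5. Ring order: the carbocycle is bought with C4; the ring oxirane is formed in step 2; the side-chain oxirane is formed in step 10.

Assumption: atom labels follow bisabolane numbering. Ring: C1 (methyl-bearing oxirane carbon), C2 (C=O), C3 (CH–OAng), C4 (CH bearing the side chain), C5, C6 (oxirane CH). Side chain: C7(=C14H2)–C8(OAng)–C9H2–C10–C11 (oxirane). In these labels the target is 1S,3S,4S,6S,8S,10R.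

**Route**

Step 1
Reactants: 1 (R)-(−)-carvone
Product: 2 (1R,5R)-cis-carveol
Conditions: NaBH4, CeCl3·7H2O, MeOH, −20 °C
Reagents that add atoms: none
Why: Luche 1,2-reduction, in which axial hydride delivery to the conformer with an equatorial isopropenyl group gives the equatorial alcohol, so the new C2 carbinol is cis to the bought C4 centre (about 95:5).

Step 2
Reactants: 2 (1R,5R)-cis-carveol
Product: 3 (1R,2R,4S,6S)-1-methyl-4-(prop-1-en-2-yl)-7-oxabicyclo[4.1.0]heptan-2-ol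
Conditions: VO(acac)2 (2 mol %), t-BuOOH, CH2Cl2, 0 °C to rt
Reagents that add atoms: tert-butyl hydroperoxide, CC(C)(C)OO
Why: Hydroxyl-directed (Sharpless-type) vanadium-catalysed epoxidation delivers oxygen to the ring alkene on the face of the C2 hydroxyl, setting C1 and C6 cis to OH and to the isopropenyl group, while the remote isopropenyl alkene is not touched.

Step 3
Reactants: 3 (1R,2R,4S,6S)-1-methyl-4-(prop-1-en-2-yl)-7-oxabicyclo[4.1.0]heptan-2-ol
Product: 4 (1S,4R,6S)-1-methyl-4-(prop-1-en-2-yl)-7-oxabicyclo[4.1.0]heptan-2-one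
Conditions: Dess–Martin periodinane, CH2Cl2, rt
Reagents that add atoms: none
Why: Dess–Martin oxidation of the secondary alcohol gives the cis-epoxy ketone without opening the oxirane, and the C2 relay centre is erased after it has fixed C1 and C6.

Step 4
Reactants: 4 (1S,4R,6S)-1-methyl-4-(prop-1-en-2-yl)-7-oxabicyclo[4.1.0]heptan-2-one
Product: 6 (1S,3S,4S,6S)-3-hydroxy-1-methyl-4-(prop-1-en-2-yl)-7-oxabicyclo[4.1.0]heptan-2-one, via potassium enolate 5 (not isolated)
Conditions: KN(SiMe3)2, THF, −78 °C; then racemic 2-(phenylsulfonyl)-3-phenyloxaziridine, −78 °C; AcOH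
Reagents that add atoms: racemic 2-(phenylsulfonyl)-3-phenyloxaziridine, O=S(=O)(c1ccccc1)N1OC1c1ccccc1
Why: Davis enolate hydroxylation, in which only C3 can be deprotonated (C1 is quaternary) and the oxidant approaches anti to the adjacent C4 isopropenyl group and to the oxirane, giving the trans (3S) alcohol under substrate control.

Step 5
Reactants: 7 angelic acid
Product: 8 (2Z)-2-methylbut-2-enoic 2,4,6-trichlorobenzoic anhydride
Conditions: 2,4,6-trichlorobenzoyl chloride (1.0 equiv), Et3N (1.05 equiv), toluene, 0 °C to rt; filtered under argon, concentrated, kept as a toluene solution (one batch, enough for steps 6 and 11)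
Reagents that add atoms: 2,4,6-trichlorobenzoyl chloride, O=C(Cl)c1c(Cl)cc(Cl)cc1Cl
Why: Acylation of the triethylammonium carboxylate by the hindered aroyl chloride gives the Yamaguchi mixed anhydride, and no nucleophilic catalyst is present that could isomerise the Z alkene to the tiglate.

Step 6
Reactants: 6 (1S,3S,4S,6S)-3-hydroxy-1-methyl-4-(prop-1-en-2-yl)-7-oxabicyclo[4.1.0]heptan-2-one; 8 (2Z)-2-methylbut-2-enoic 2,4,6-trichlorobenzoic anhydride
Product: 9 (1S,3S,4S,6S)-1-methyl-2-oxo-4-(prop-1-en-2-yl)-7-oxabicyclo[4.1.0]heptan-3-yl (2Z)-2-methylbut-2-enoate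
Conditions: 8 (3 equiv), Et3N (3 equiv), toluene, 75 °C
Reagents that add atoms: none
Why: Yamaguchi-type esterification, in which the alcohol attacks the unhindered angeloyl carbonyl of the mixed anhydride without a nucleophilic catalyst, so the angeloyl group is transferred without Z-to-E isomerisation and no stereocentre is touched.

Step 7
Reactants: 9 (1S,3S,4S,6S)-1-methyl-2-oxo-4-(prop-1-en-2-yl)-7-oxabicyclo[4.1.0]heptan-3-yl (2Z)-2-methylbut-2-enoate
Product: 12 (1S,3S,4S,6S)-1-methyl-2-oxo-4-(3-oxoprop-1-en-2-yl)-7-oxabicyclo[4.1.0]heptan-3-yl (2Z)-2-methylbut-2-enoate, via allylseleninic acid 10 (not isolated), via primary allylic alcohol 11 (not isolated)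
Conditions: SeO2 (2 equiv), 1,4-dioxane, 80 °C
Reagents that add atoms: selenium dioxide, O=[Se]=O
Why: Riley allylic oxidation, in which an ene reaction at the isopropenyl group gives the allylseleninic acid, its [2,3]-sigmatropic rearrangement forms the C8–O bond and restores the 1,1-disubstituted alkene, and the primary allylic alcohol is oxidised on to the enal; no stereocentre is created.

Step 8
Reactants: 12 (1S,3S,4S,6S)-1-methyl-2-oxo-4-(3-oxoprop-1-en-2-yl)-7-oxabicyclo[4.1.0]heptan-3-yl (2Z)-2-methylbut-2-enoate; 13 3-bromo-3-methylbutan-2-one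
Product: 15 (1S,3S,4S,6S)-4-[(3S)-6-bromo-3-hydroxy-6-methyl-5-oxohept-1-en-2-yl]-1-methyl-2-oxo-7-oxabicyclo[4.1.0]heptan-3-yl (2Z)-2-methylbut-2-enoate, via dibutylboron enolate 14 (not isolated)
Conditions: 13, Bu2BOTf, i-Pr2NEt, CH2Cl2, −78 °C; then 12, −78 to −40 °C; MeOH, pH 7 buffer
Reagents that add atoms: none
Why: Boron-mediated aldol 1,2-addition of the methyl ketone enolate to the enal forms the C8–C9 bond; C8 is set only by substrate control from the neighbouring C4 and C3 centres, a bias whose size and sense are not secured, so the (8S) epimer is separated by chromatography.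

Step 9
Reactants: 15 (1S,3S,4S,6S)-4-[(3S)-6-bromo-3-hydroxy-6-methyl-5-oxohept-1-en-2-yl]-1-methyl-2-oxo-7-oxabicyclo[4.1.0]heptan-3-yl (2Z)-2-methylbut-2-enoate
Product: 17 (1S,3S,4S,6S)-4-[(3S,5R)-6-bromo-3,5-dihydroxy-6-methylhept-1-en-2-yl]-1-methyl-2-oxo-7-oxabicyclo[4.1.0]heptan-3-yl (2Z)-2-methylbut-2-enoate, via diethylboron chelate 16 (not isolated)
Conditions: Et2BOMe, THF/MeOH (4:1), −78 °C; then NaBH4, −78 °C; MeOH co-evaporation
Reagents that add atoms: none
Why: Narasaka–Prasad reduction, in which external hydride attacks the six-membered boron chelate of the β-hydroxy ketone to give the 1,3-syn diol (typically 20:1 or better), so C10 is set by C8, while the unchelated, hindered ring ketone and the ester should react much more slowly at −78 °C.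

Step 10
Reactants: 17 (1S,3S,4S,6S)-4-[(3S,5R)-6-bromo-3,5-dihydroxy-6-methylhept-1-en-2-yl]-1-methyl-2-oxo-7-oxabicyclo[4.1.0]heptan-3-yl (2Z)-2-methylbut-2-enoate
Product: 18 (1S,3S,4S,6S)-4-{(3S)-4-[(2R)-3,3-dimethyloxiran-2-yl]-3-hydroxybut-1-en-2-yl}-1-methyl-2-oxo-7-oxabicyclo[4.1.0]heptan-3-yl (2Z)-2-methylbut-2-enoate
Conditions: DBU, CH2Cl2, 0 °C to rt
Reagents that add atoms: none
Why: Intramolecular Williamson etherification (3-exo-tet), in which the C10 oxygen displaces the tertiary bromide at C11 and closes the oxirane with retention at C10, using a non-nucleophilic base that spares the angelate.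

Step 11
Reactants: 18 (1S,3S,4S,6S)-4-{(3S)-4-[(2R)-3,3-dimethyloxiran-2-yl]-3-hydroxybut-1-en-2-yl}-1-methyl-2-oxo-7-oxabicyclo[4.1.0]heptan-3-yl (2Z)-2-methylbut-2-enoate; 8 (2Z)-2-methylbut-2-enoic 2,4,6-trichlorobenzoic anhydride
Product: 19 (1S,3S,4S,6S)-4-{(3S)-4-[(2R)-3,3-dimethyloxiran-2-yl]-3-[(2Z)-2-methylbut-2-enoyloxy]but-1-en-2-yl}-1-methyl-2-oxo-7-oxabicyclo[4.1.0]heptan-3-yl (2Z)-2-methylbut-2-enoate
Conditions: 8 (3 equiv), Et3N (3 equiv), toluene, 75 °C
Reagents that add atoms: none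
Why: Yamaguchi-type esterification of the C8 alcohol proceeds with retention at C8 and without angelate isomerisation, under buffered basic conditions intended to leave both oxiranes intact.

**Compound list**

1 | (R)-(−)-carvone, (5R)-2-methyl-5-(prop-1-en-2-yl)cyclohex-2-en-1-one | C=C(C)[C@@H]1CC=C(C)C(=O)C1 | starting material
2 | (−)-cis-carveol, (1R,5R)-2-methyl-5-(prop-1-en-2-yl)cyclohex-2-en-1-ol | C=C(C)[C@@H]1CC=C(C)[C@H](O)C1 | intermediate
3 | (1R,2R,4S,6S)-1-methyl-4-(prop-1-en-2-yl)-7-oxabicyclo[4.1.0]heptan-2-ol (OH, oxirane O and isopropenyl all cis) | C=C(C)[C@@H]1C[C@@H]2O[C@]2(C)[C@H](O)C1 | intermediate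
4 | (1S,4R,6S)-1-methyl-4-(prop-1-en-2-yl)-7-oxabicyclo[4.1.0]heptan-2-one (cis-carvone oxide) | C=C(C)[C@@H]1C[C@@H]2O[C@]2(C)C(=O)C1 | intermediate
5 | potassium (1S,4R,6S)-1-methyl-4-(prop-1-en-2-yl)-7-oxabicyclo[4.1.0]hept-2-en-2-olate | C=C(C)[C@@H]1C[C@@H]2O[C@]2(C)C([O-])=C1.[K+] | intermediate
6 | (1S,3S,4S,6S)-3-hydroxy-1-methyl-4-(prop-1-en-2-yl)-7-oxabicyclo[4.1.0]heptan-2-one | C=C(C)[C@@H]1C[C@@H]2O[C@]2(C)C(=O)[C@H]1O | intermediate
7 | angelic acid, (2Z)-2-methylbut-2-enoic acid | C/C=C(/C)C(=O)O | starting material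
8 | (2Z)-2-methylbut-2-enoic 2,4,6-trichlorobenzoic anhydride (isolated as a filtered toluene solution) | C/C=C(/C)C(=O)OC(=O)c1c(Cl)cc(Cl)cc1Cl | intermediate
9 | (1S,3S,4S,6S)-1-methyl-2-oxo-4-(prop-1-en-2-yl)-7-oxabicyclo[4.1.0]heptan-3-yl (2Z)-2-methylbut-2-enoate | C=C(C)[C@@H]1C[C@@H]2O[C@]2(C)C(=O)[C@H]1OC(=O)/C(C)=C\C | intermediate
10 | 2-[(1S,3S,4S,6S)-1-methyl-3-{[(2Z)-2-methylbut-2-enoyl]oxy}-2-oxo-7-oxabicyclo[4.1.0]heptan-4-yl]prop-2-ene-1-seleninic acid | C=C(C[Se](=O)O)[C@@H]1C[C@@H]2O[C@]2(C)C(=O)[C@H]1OC(=O)/C(C)=C\C | intermediate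
11 | (1S,3S,4S,6S)-4-(3-hydroxyprop-1-en-2-yl)-1-methyl-2-oxo-7-oxabicyclo[4.1.0]heptan-3-yl (2Z)-2-methylbut-2-enoate | C=C(CO)[C@@H]1C[C@@H]2O[C@]2(C)C(=O)[C@H]1OC(=O)/C(C)=C\C | intermediate
12 | (1S,3S,4S,6S)-1-methyl-2-oxo-4-(3-oxoprop-1-en-2-yl)-7-oxabicyclo[4.1.0]heptan-3-yl (2Z)-2-methylbut-2-enoate | C=C(C=O)[C@@H]1C[C@@H]2O[C@]2(C)C(=O)[C@H]1OC(=O)/C(C)=C\C | intermediate
13 | 3-bromo-3-methylbutan-2-one | CC(=O)C(C)(C)Br | starting material
14 | [(3-bromo-3-methylbut-1-en-2-yl)oxy]dibutylborane | C=C(OB(CCCC)CCCC)C(C)(C)Br | intermediate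
15 | (1S,3S,4S,6S)-4-[(3S)-6-bromo-3-hydroxy-6-methyl-5-oxohept-1-en-2-yl]-1-methyl-2-oxo-7-oxabicyclo[4.1.0]heptan-3-yl (2Z)-2-methylbut-2-enoate | C=C([C@@H](O)CC(=O)C(C)(C)Br)[C@@H]1C[C@@H]2O[C@]2(C)C(=O)[C@H]1OC(=O)/C(C)=C\C | intermediate
16 | C8-O-diethylboryl chelate of 15, (1S,3S,4S,6S)-4-{(3S)-6-bromo-3-[(diethylboranyl)oxy]-6-methyl-5-oxohept-1-en-2-yl}-1-methyl-2-oxo-7-oxabicyclo[4.1.0]heptan-3-yl (2Z)-2-methylbut-2-enoate | C=C([C@H](CC(=O)C(C)(C)Br)OB(CC)CC)[C@@H]1C[C@@H]2O[C@]2(C)C(=O)[C@H]1OC(=O)/C(C)=C\C | intermediate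
17 | (1S,3S,4S,6S)-4-[(3S,5R)-6-bromo-3,5-dihydroxy-6-methylhept-1-en-2-yl]-1-methyl-2-oxo-7-oxabicyclo[4.1.0]heptan-3-yl (2Z)-2-methylbut-2-enoate | C=C([C@@H](O)C[C@@H](O)C(C)(C)Br)[C@@H]1C[C@@H]2O[C@]2(C)C(=O)[C@H]1OC(=O)/C(C)=C\C | intermediate
18 | (1S,3S,4S,6S)-4-{(3S)-4-[(2R)-3,3-dimethyloxiran-2-yl]-3-hydroxybut-1-en-2-yl}-1-methyl-2-oxo-7-oxabicyclo[4.1.0]heptan-3-yl (2Z)-2-methylbut-2-enoate | C=C([C@@H](O)C[C@H]1OC1(C)C)[C@@H]1C[C@@H]2O[C@]2(C)C(=O)[C@H]1OC(=O)/C(C)=C\C | intermediate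
19 | CNP0247177.2, (1S,3S,4S,6S)-4-{(3S)-4-[(2R)-3,3-dimethyloxiran-2-yl]-3-[(2Z)-2-methylbut-2-enoyloxy]but-1-en-2-yl}-1-methyl-2-oxo-7-oxabicyclo[4.1.0]heptan-3-yl (2Z)-2-methylbut-2-enoate | C=C([C@H](C[C@H]1OC1(C)C)OC(=O)/C(C)=C\C)[C@@H]1C[C@@H]2O[C@]2(C)C(=O)[C@H]1OC(=O)/C(C)=C\C | target

**Step count and risks**

Total step count: 11. Longest linear sequence: 10 steps (steps 1 to 4 and 6 to 11, from 1 to 19); step 5 is a one-step side branch that makes the acylating agent 8 for both esterifications.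

The three steps most likely to fail are steps 7, 8 and 9.

The Riley oxidation (step 7) may take the ring methine hydrogen at C4 instead of the methyl hydrogen, attack the ketone α-position at C3, or stop at the allylic alcohol. The fallback sets out from 9 and comes back at 12. Ene-type chlorination with hypochlorous acid (Ca(OCl)2, solid CO2, CH2Cl2/H2O, 0 °C) attacks only the electron-rich isopropenyl group and gives the allylic chloride F1. Oxidation of F1 with N-methylmorpholine N-oxide (KI cat., MeCN, 40 °C; Ganem oxidation) then gives enal 12.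

The aldol (step 8) is the weakest stereochemical point: the ring centres may give little bias at C8, or favour the wrong epimer. The fallback makes the other epimer productive; it sets out from 12 and comes back at 19. The same aldol delivers the (8R)-aldol F2. Saksena–Evans reduction with Me4NBH(OAc)3 (MeCN/AcOH, −25 °C; internal hydride delivery, which cannot reduce the undirected ring ketone) gives the 1,3-anti bromo diol F3. DBU closes it to the (8R,10R)-epoxy alcohol F4. Mitsunobu esterification of F4 with 7 (PPh3, diisopropyl azodicarboxylate, toluene, 0 °C) inverts C8 and gives 19 directly, so both C8 epimers converge on the target.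

The syn reduction (step 9) may also reduce the electron-poor ring ketone. The fallback avoids hydride altogether; it sets out from 12 and comes back at 18. The allyl donor 2,3,3-trimethylpent-4-en-2-ol F5 is first made from acetone and prenyl bromide with Zn dust in THF/saturated aqueous NH4Cl (γ-selective Barbier addition). Allyl transfer from F5 to enal 12 with Sn(OTf)2 (5 mol %) in CH2Cl2 at 0 °C forms the C8–C9 bond by a 2-oxonia-Cope [3,3]-sigmatropic rearrangement. It gives, after separation of the C8 epimers, the (8S)-homoallylic alcohol F6. Buffered mCPBA (1.0 equiv, NaHCO3, CH2Cl2, −20 °C) then epoxidises the trisubstituted alkene, the most electron-rich one in F6, and gives 18, which is separated from its C10 epimer. A hydroxyl-directed metal-catalysed epoxidation is not used here because it would favour the allylic 1,1-disubstituted alkene. Selectivity at C10 is low in this variant, so it costs material.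

Further compounds
F1 | step 7 | (1S,3S,4S,6S)-4-(3-chloroprop-1-en-2-yl)-1-methyl-2-oxo-7-oxabicyclo[4.1.0]heptan-3-yl (2Z)-2-methylbut-2-enoate | C=C(CCl)[C@@H]1C[C@@H]2O[C@]2(C)C(=O)[C@H]1OC(=O)/C(C)=C\C
F2 | step 8 | (1S,3S,4S,6S)-4-[(3R)-6-bromo-3-hydroxy-6-methyl-5-oxohept-1-en-2-yl]-1-methyl-2-oxo-7-oxabicyclo[4.1.0]heptan-3-yl (2Z)-2-methylbut-2-enoate | C=C([C@H](O)CC(=O)C(C)(C)Br)[C@@H]1C[C@@H]2O[C@]2(C)C(=O)[C@H]1OC(=O)/C(C)=C\C
F3 | step 8 | (1S,3S,4S,6S)-4-[(3R,5R)-6-bromo-3,5-dihydroxy-6-methylhept-1-en-2-yl]-1-methyl-2-oxo-7-oxabicyclo[4.1.0]heptan-3-yl (2Z)-2-methylbut-2-enoate | C=C([C@H](O)C[C@@H](O)C(C)(C)Br)[C@@H]1C[C@@H]2O[C@]2(C)C(=O)[C@H]1OC(=O)/C(C)=C\C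
F4 | step 8 | (1S,3S,4S,6S)-4-{(3R)-4-[(2R)-3,3-dimethyloxiran-2-yl]-3-hydroxybut-1-en-2-yl}-1-methyl-2-oxo-7-oxabicyclo[4.1.0]heptan-3-yl (2Z)-2-methylbut-2-enoate | C=C([C@H](O)C[C@H]1OC1(C)C)[C@@H]1C[C@@H]2O[C@]2(C)C(=O)[C@H]1OC(=O)/C(C)=C\C
F5 | step 9 | 2,3,3-trimethylpent-4-en-2-ol | C=CC(C)(C)C(C)(C)O
F6 | step 9 | (1S,3S,4S,6S)-4-[(3S)-3-hydroxy-6-methylhepta-1,5-dien-2-yl]-1-methyl-2-oxo-7-oxabicyclo[4.1.0]heptan-3-yl (2Z)-2-methylbut-2-enoate | C=C([C@@H](O)CC=C(C)C)[C@@H]1C[C@@H]2O[C@]2(C)C(=O)[C@H]1OC(=O)/C(C)=C\C
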